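Late in the north-west run the solid substrate shrinks slowly, and I read that run's first and last rows against each other.

| flask | solid substrate | coupling partner | remark | time |
|---|---|---|---|---|
| north-west | 0.54 M | 0.40 M | run made earlier |  |
| south | 0.40 M | 0.40 M | run made earlier |  |
| grey | 0.80 M | 0.400 M |  | 50 min |
| amber | 0.80 M | 0.960 M |  | 50 min |
| teal | 0.80 M | 2.00 M |  | 50 min |

| run | time / min | first product / % | solid substrate / % |
|---|---|---|---|
| north-west | 2.00 | 2.0 | 68.4 |
| north-west | 4.00 | 5.7 | 45.4 |
| north-west | 6.00 | 12.6 | 32.8 |
| north-west | 8.00 | 16.5 | 22.2 |
| north-west | 10.0 | 22.4 | 13.5 |
| south | 0.833 | 0.2 | 79.2 |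
| south | 2.50 | 4.8 | 47.7 |
| south | 5.00 | 12.8 | 18.4 |
| south | 8.00 | 23.6 | 0.4 |
| south | 10.0 | 29.0 | 0 |

(standard deviation of a reading: 0.5 percentage points)

- solid substrate is a solid; its amount is given per volume of the solution
- steps that have been proposed: solid substrate <-> starting material; starting material + coupling partner -> first product; coupling partner + first product <-> bis adduct
- at the start none of the solid substrate is in solution

1. first product at the end, in percent of the solid substrate charged, for each flask in turn (grey, amber, teal)

Call A the starting material in solution and B the coupling partner, and count no bis adduct for now. Up to 2.00 min the solid goes at 0.0853 M/min while A averages 0.0799 M. Between the last two rows it goes at 0.0235 M/min while A averages 0.339 M. A straight line through these two pairs gives a dissolving constant k_d of 0.239 /min and a saturation level S of 0.437 M, both read from scattered rows. Over those last rows B averages 0.295 M, so the growth of first product gives a coupling constant k of 0.160 /M/min.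

I carry one quantity, the crossover partner level Bc = k_d/k, 1.50 M, where the pseudo-first-order coupling constant kB equals k_d. While solid remains, A rests near S/(1 + B/Bc), much as a Michaelis constant marks a half point. Well below Bc I take coupling as the rate-limiting step; near Bc the two steps run at like rates.

Grey's charge is less than Bc, so I take A as S. The partner's half-life is then ln(2)/(kS), 9.95 min, and by 50 min first product nears 48.5%. Teal's charge is more than Bc, so with B held at that charge I reckon A resting near 0.187 M and the solid lasting about 13.4 min. These runs give me no firm constant for bis adduct, so I commit no figure for amber or teal.

The forecast gives 38%, 55% and 15%; its grey figure is lower than mine, and its teal first product “then drains to bis adduct”.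

The flasks give 45.1%, 81.4% and 68.7%.

    solid substrate ⇌ starting material, rate k1*(cs1 - [starting material]) while solid is left; crystals form when [starting material] > cs1 (solubility = 0.410 M, k = 0.280 /min)
    starting material + coupling partner → first product (k = 0.160 /M/min)
    coupling partner + first product ⇌ bis adduct (K = 0.480 /M, k = 0.0570 /M/min)

In grey, coupling ran while solid remained: at 25.0 min, with 17.5% still solid and the partner at 0.107 M, starting material stood at 0.381 M, where S/(1 + B/Bc) gives 0.408 M. In amber, whose charge is less than Bc, the same reckoning with B held at that charge has the solid lasting about 19.6 min, and the flask shows 0% solid at 25.0 min. In teal, the solid stood at 0% by 25.0 min, and first product then moved from 67.4% to 68.7% at 50.0 min, beside 31.3% bis adduct.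

(All runs come from a simulation with constants of no real substance, noise included.)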